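**Assumption:** the trans ring fusion of the peroxide/γ‑lactone bicycle encoded in the SMILES is taken literally, and (+)-larixyl acetate (larch‑oleoresin labdane, one acetylation from larixol) is taken as a commercial starting material.

**Locants:** labdane numbering for the diterpene part (C16 = carbon on C13, C17 = carbon on C8, C18 = 4α carbon, C19 = 4β‑methyl, C20 = 10β‑methyl); 1′–6′ for the six‑carbon chain from aldehyde 21 (1′ is bonded to C13, 6′ becomes the lactone carbonyl).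

**Retrosynthetic overview**
1. γ‑Lactone (last ring): oxidative lactonisation of the 3′‑OH/6′‑OH diol 28.
2. 1,2‑Dioxane (second‑last ring): new perhydrolytic annulation in which H2O2 joins C4′ (epoxide, inversion) and C1′ (allylic mesylate, inversion) of 25.
3. C13–C1′ bond: asymmetric Ni/Cr coupling of vinyl triflate 16 with aldehyde 21; C3′/C4′ set by Shi epoxidation.
4. Decalin from the chiral pool (larixyl acetate): side‑chain cleavage, C8 hydration, 6α‑O‑directed C–H oxidation of the 4α‑methyl (transient 18,6α‑lactone) to the 4α‑ester.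
5. Aldehyde 21 from a butynyl silyl ether by Zr‑catalysed carboalumination and oxirane opening.

**Route**

Step 1
Reactants: 1 (+)-larixyl acetate
Product: 2 methyl ketone 6α-acetoxy-14,15-dinorlabd-8(17)-en-13-one
Conditions: KMnO4, acetone/H2O, 0 °C
Reagents that add atoms: none
Why: Permanganate oxidative cleavage of the vinyl carbinol (glycol formation, then C13–C14 scission) gives the methyl ketone while the hindered exocyclic alkene and the acetate survive; no stereocentre is touched.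

Step 2
Reactants: 2 methyl ketone
Product: 4 tertiary alcohol 6α-acetoxy-8α-hydroxy-14,15-dinorlabdan-13-one (8β-methyl), via 8α-hydroperoxide 3 (not isolated)
Conditions: Co(acac)2 (cat.), PhSiH3, O2 (1 atm), THF, rt
Reagents that add atoms: dioxygen, O=O
Why: Mukaiyama hydration: Co–H hydrogen‑atom transfer to the 1,1‑disubstituted alkene gives the tertiary C8 radical, which takes up O2 on the α face away from the axial C10 methyl, setting 8α‑O/8β‑CH3.

Step 3
Reactants: 4 tertiary alcohol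
Product: 5 silyl ether 6α-acetoxy-8α-(triethylsilyloxy)-14,15-dinorlabdan-13-one
Conditions: TESOTf, 2,6-lutidine, CH2Cl2, −78 → 0 °C
Reagents that add atoms: triethylsilyl trifluoromethanesulfonate, CC[Si](CC)(CC)OS(=O)(=O)C(F)(F)F
Why: Silyl triflate silylation masks the tertiary alcohol so that it cannot form an alkoxyl radical in step 5.

Step 4
Reactants: 5 silyl ether
Product: 6 alcohol 6α-hydroxy-8α-(triethylsilyloxy)-14,15-dinorlabdan-13-one
Conditions: K2CO3 (cat.), MeOH, 40 °C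
Reagents that add atoms: none
Why: Base‑catalysed transesterification frees only the 6α‑hydroxyl needed as the radical‑relay handle; the silyl ether and ketone are inert.

Step 5
Reactants: 6 alcohol
Product: 9 cyclic ether 6α,18-epoxy-8α-(triethylsilyloxy)-14,15-dinorlabdan-13-one (oxolane from the 4α carbon to the 6α oxygen), via hypoiodite 7 (not isolated), via iodo alcohol 8 (not isolated)
Conditions: PhI(OAc)2, I2, cyclohexane, hν (W lamp), 40 °C
Reagents that add atoms: none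
Why: Suárez hypoiodite reaction: the 6α‑alkoxyl radical abstracts hydrogen by 1,5‑HAT from the peri‑disposed equatorial 4α‑methyl (O···C about 2.5 Å; the axial 4β‑methyl is about 3.5 Å away), and iodination/ring closure differentiates the geminal methyls and so sets C4 (R).

Step 6
Reactants: 9 cyclic ether
Product: 11 lactone 13-oxo-8α-(triethylsilyloxy)-14,15-dinorlabdan-18,6α-olide, via lactol 10 (not isolated)
Conditions: RuCl3·xH2O (cat.), NaIO4, CCl4/MeCN/H2O, rt
Reagents that add atoms: sodium periodate, [Na+].[O-]I(=O)(=O)=O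
Why: RuO4 ether‑to‑lactone oxidation attacks the accessible ether CH2 (the C6 methine is shielded by three axial methyls), bringing the 4α carbon to the carboxyl level.

Step 7
Reactants: 11 lactone
Product: 13 hydroxy ester methyl 6α-hydroxy-13-oxo-8α-(triethylsilyloxy)-14,15-dinorlabdan-18-oate, via potassium carboxylate 12 (not isolated)
Conditions: KOH (1.1 equiv), MeOH/H2O, 60 °C; evaporate; MeI, DMF, rt
Reagents that add atoms: potassium hydroxide, [K+].[OH-]; iodomethane, CI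
Why: Saponification opens the strained lactone and SN2 methylation of the carboxylate salt traps the 4α‑methyl ester before it can relactonise.

Step 8
Reactants: 13 hydroxy ester
Product: 14 keto ester methyl 13-oxo-6α,8α-bis(triethylsilyloxy)-14,15-dinorlabdan-18-oate
Conditions: TESOTf, 2,6-lutidine, CH2Cl2, −78 °C
Reagents that add atoms: triethylsilyl trifluoromethanesulfonate, CC[Si](CC)(CC)OS(=O)(=O)C(F)(F)F
Why: Silylation blocks the 6α‑hydroxyl so that it can neither relactonise under base nor be sulfonylated in step 14.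

Step 9
Reactants: 14 keto ester
Product: 16 vinyl triflate methyl 6α,8α-bis(triethylsilyloxy)-13-(trifluoromethylsulfonyloxy)-14,15-dinorlabd-13(16)-en-18-oate, via potassium enolate 15 (not isolated)
Conditions: KHMDS, THF, −78 °C; PhNTf2, −78 → 0 °C
Reagents that add atoms: N-phenylbis(trifluoromethanesulfonimide), O=S(=O)(N(c1ccccc1)S(=O)(=O)C(F)(F)F)C(F)(F)F
Why: Kinetic deprotonation on the methyl side and O‑triflation (enol triflate formation) give the 2‑triflyloxy‑1‑alkene that carries C13 and the future exo‑methylene.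

Step 10
Reactants: 17 tert-butyl(but-3-yn-1-yloxy)dimethylsilane
Product: 20 (E)-6-(tert-butyldimethylsilyloxy)-4-methylhex-3-en-1-ol, via alkenylalane 18 (not isolated), via lithium alanate 19 (not isolated)
Conditions: AlMe3, Cp2ZrCl2 (cat.), CH2Cl2, 0 °C → rt; n-BuLi, THF, −78 °C; oxirane, −78 °C → rt
Reagents that add atoms: trimethylaluminium, C[Al](C)C; oxirane, C1CO1
Why: Negishi Zr‑catalysed syn‑carboalumination fixes the E trisubstituted alkene (methyl and Al cis), and the alanate opens oxirane to add the two‑carbon carbinol arm.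

Step 11
Reactants: 20 homoallylic alcohol
Product: 21 (E)-6-(tert-butyldimethylsilyloxy)-4-methylhex-3-enal
Conditions: Dess–Martin periodinane, CH2Cl2, 0 °C; filtered and used at once
Reagents that add atoms: none
Why: Dess–Martin oxidation under near‑neutral conditions gives the β,γ‑unsaturated aldehyde without moving the alkene into conjugation.

Step 12
Reactants: 16 vinyl triflate; 21 aldehyde
Product: 23 allylic alcohol methyl (1′S,3′E)-13-[6′-(tert-butyldimethylsilyloxy)-1′-hydroxy-4′-methylhex-3′-enyl]-6α,8α-bis(triethylsilyloxy)-14,15-dinorlabd-13(16)-en-18-oate, via alkenylchromium species 22 (not isolated)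
Conditions: CrCl2, NiCl2 (cat.), Kishi chiral sulfonamide ligand (antipode giving 1′S; pre-complexed with Et3N), THF, rt
Reagents that add atoms: none
Why: Asymmetric Nozaki–Hiyama–Kishi coupling: the Ni‑generated alkenyl–Cr(III) adds to the aldehyde within the chiral sulfonamide–chromium complex, forming the C13–C1′ bond and the 1′S carbinol under ligand control.

Step 13
Reactants: 23 allylic alcohol
Product: 24 epoxy alcohol (1′S,3′S,4′S)-3′,4′-epoxide of 23
Conditions: ent-Shi ketone (L-fructose-derived, 30 mol%), Oxone, K2CO3, Bu4NHSO4, MeCN/DMM–aq. borate buffer, 0 °C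
Reagents that add atoms: potassium peroxymonosulfate (Oxone), [K+].[O-]S(=O)(=O)OO
Why: Shi epoxidation: the chiral dioxirane reacts only with the electron‑rich E‑trisubstituted alkene through the spiro transition state, and the L‑series ketone gives the (3′S,4′S)‑epoxide (the D‑fructose ketone gives the R,R sense) while the 1,1‑disubstituted alkene is left.

Step 14
Reactants: 24 epoxy alcohol
Product: 25 epoxy mesylate (1′S,3′S,4′S)-1′-O-methanesulfonate of 24
Conditions: Ms2O, i-Pr2NEt, CH2Cl2, −40 °C; used crude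
Reagents that add atoms: methanesulfonic anhydride, CS(=O)(=O)OS(C)(=O)=O
Why: Sulfonylation with the anhydride (no chloride to cause SN2/SN2′ exchange) makes the leaving group with retention and stops the C1′ oxygen from opening the epoxide in a 5‑endo sense.

Step 15
Reactants: 25 epoxy mesylate
Product: 27 1,2-dioxane methyl 13-[(3R,5S,6R)-6-(2-(tert-butyldimethylsilyloxy)ethyl)-5-hydroxy-6-methyl-1,2-dioxan-3-yl]-6α,8α-bis(triethylsilyloxy)-14,15-dinorlabd-13(16)-en-18-oate, via hydroperoxy mesylate 26 (not isolated)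
Conditions: H2O2 (ethereal, 10 equiv), H3PMo12O40 (2 mol%), Et2O, 0 °C; cold aq. wash; then Cs2CO3, MeCN, 0 °C
Reagents that add atoms: hydrogen peroxide, OO
Why: Proposed new method: an acid/base‑switched perhydrolytic annulation in which H2O2 is a two‑point linchpin between an epoxide and an allylic sulfonate – the Mo(VI) heteropolyacid activates the trisubstituted epoxide so that H2O2 opens it at the tertiary C4′ with inversion (3′‑OH retained), and after excess H2O2 is washed out the carbonate‑generated tertiary peroxide anion displaces the 1′‑mesylate by 6‑exo‑tet SN2 with inversion (1′S → 1′R), so all three dioxane stereocentres come from stereospecific events and not from chair preferences (which would put the alkenyl group on the wrong face); the closest known reactions are Mo‑catalysed perhydrolysis of epoxides to β‑hydroxy hydroperoxides and base‑mediated intramolecular alkylation of hydroperoxides by sulfonates, not yet combined on one substrate or run with an allylic secondary sulfonate carried through the acidic stage.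

Step 16
Reactants: 27 1,2-dioxane
Product: 28 tetraol (27 without its three silyl groups: 6α-OH; 8α-OH; 3′-OH; 6′-OH)
Conditions: HF·pyridine, pyridine, THF, 0 °C → rt
Reagents that add atoms: none
Why: Buffered fluoride desilylation cleaves the TBS and both TES ethers while the dialkyl peroxide, the allylic system and the ester are left alone.

Step 17
Reactants: 28 tetraol
Product: 31 target CNP0162504.1, via hydroxy aldehyde 29 (not isolated), via lactol 30 (not isolated)
Conditions: TEMPO (0.2 equiv), PhI(OAc)2 (2.5 equiv), CH2Cl2, rt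
Reagents that add atoms: none
Why: TEMPO/PhI(OAc)2 oxidative lactonisation: the oxoammonium salt oxidises only the primary alcohol, the aldehyde is captured by the equatorial 3′‑OH as the lactol and oxidised on to the γ‑lactone, so the trans fusion follows from the C3′/C4′ configurations set in steps 13 and 15.

**Compound list**

1 | (+)-larixyl acetate, (13S)-6α-acetoxylabda-8(17),14-dien-13-ol | C=C[C@@](C)(O)CC[C@@H]1[C@@]2(C)CCCC(C)(C)[C@@H]2[C@@H](OC(C)=O)CC1=C | starting material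
2 | 6α-acetoxy-14,15-dinorlabd-8(17)-en-13-one | CC(=O)CC[C@@H]1[C@@]2(C)CCCC(C)(C)[C@@H]2[C@@H](OC(C)=O)CC1=C | intermediate
3 | 6α-acetoxy-8α-hydroperoxy-14,15-dinorlabdan-13-one | CC(=O)CC[C@@H]1[C@@]2(C)CCCC(C)(C)[C@@H]2[C@@H](OC(C)=O)C[C@@]1(C)OO | intermediate
4 | 6α-acetoxy-8α-hydroxy-14,15-dinorlabdan-13-one | CC(=O)CC[C@@H]1[C@@]2(C)CCCC(C)(C)[C@@H]2[C@@H](OC(C)=O)C[C@@]1(C)O | intermediate
5 | 6α-acetoxy-8α-(triethylsilyloxy)-14,15-dinorlabdan-13-one | CC(=O)CC[C@@H]1[C@@]2(C)CCCC(C)(C)[C@@H]2[C@@H](OC(C)=O)C[C@@]1(C)O[Si](CC)(CC)CC | intermediate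
6 | 6α-hydroxy-8α-(triethylsilyloxy)-14,15-dinorlabdan-13-one | CC(=O)CC[C@@H]1[C@@]2(C)CCCC(C)(C)[C@@H]2[C@@H](O)C[C@@]1(C)O[Si](CC)(CC)CC | intermediate
7 | 6α-hypoiodite of 6 | CC(=O)CC[C@@H]1[C@@]2(C)CCCC(C)(C)[C@@H]2[C@@H](OI)C[C@@]1(C)O[Si](CC)(CC)CC | intermediate
8 | 6α-hydroxy-18-iodo-8α-(triethylsilyloxy)-14,15-dinorlabdan-13-one (4α-CH2I) | CC(=O)CC[C@@H]1[C@@]2(C)CCC[C@@](C)(CI)[C@@H]2[C@@H](O)C[C@@]1(C)O[Si](CC)(CC)CC | intermediate
9 | 6α,18-epoxy-8α-(triethylsilyloxy)-14,15-dinorlabdan-13-one | CC(=O)CC[C@@H]1[C@@]2(C)CCC[C@@](C)(CO3)[C@@H]2[C@@H]3C[C@@]1(C)O[Si](CC)(CC)CC | intermediate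
10 | 6α,18-epoxy-18-hydroxy-8α-(triethylsilyloxy)-14,15-dinorlabdan-13-one (lactol) | CC(=O)CC[C@@H]1[C@@]2(C)CCC[C@@](C)(C(O)O3)[C@@H]2[C@@H]3C[C@@]1(C)O[Si](CC)(CC)CC | intermediate
11 | 13-oxo-8α-(triethylsilyloxy)-14,15-dinorlabdan-18,6α-olide | CC(=O)CC[C@@H]1[C@@]2(C)CCC[C@@](C)(C(=O)O3)[C@@H]2[C@@H]3C[C@@]1(C)O[Si](CC)(CC)CC | intermediate
12 | potassium 6α-hydroxy-13-oxo-8α-(triethylsilyloxy)-14,15-dinorlabdan-18-oate | CC(=O)CC[C@@H]1[C@@]2(C)CCC[C@@](C)(C(=O)[O-])[C@@H]2[C@@H](O)C[C@@]1(C)O[Si](CC)(CC)CC.[K+] | intermediate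
13 | methyl 6α-hydroxy-13-oxo-8α-(triethylsilyloxy)-14,15-dinorlabdan-18-oate (4α-CO2Me, 4β-Me) | CC(=O)CC[C@@H]1[C@@]2(C)CCC[C@@](C)(C(=O)OC)[C@@H]2[C@@H](O)C[C@@]1(C)O[Si](CC)(CC)CC | intermediate
14 | methyl 13-oxo-6α,8α-bis(triethylsilyloxy)-14,15-dinorlabdan-18-oate | CC(=O)CC[C@@H]1[C@@]2(C)CCC[C@@](C)(C(=O)OC)[C@@H]2[C@@H](O[Si](CC)(CC)CC)C[C@@]1(C)O[Si](CC)(CC)CC | intermediate
15 | potassium 13(16)-enolate of 14 | C=C([O-])CC[C@@H]1[C@@]2(C)CCC[C@@](C)(C(=O)OC)[C@@H]2[C@@H](O[Si](CC)(CC)CC)C[C@@]1(C)O[Si](CC)(CC)CC.[K+] | intermediate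
16 | methyl 6α,8α-bis(triethylsilyloxy)-13-(trifluoromethylsulfonyloxy)-14,15-dinorlabd-13(16)-en-18-oate | C=C(OS(=O)(=O)C(F)(F)F)CC[C@@H]1[C@@]2(C)CCC[C@@](C)(C(=O)OC)[C@@H]2[C@@H](O[Si](CC)(CC)CC)C[C@@]1(C)O[Si](CC)(CC)CC | intermediate
17 | tert-butyl(but-3-yn-1-yloxy)dimethylsilane | C#CCCO[Si](C)(C)C(C)(C)C | starting material
18 | (E)-[4-(tert-butyldimethylsilyloxy)-2-methylbut-1-enyl]dimethylalane | C[Al](C)/C=C(\C)CCO[Si](C)(C)C(C)(C)C | intermediate
19 | lithium butyl[(E)-4-(tert-butyldimethylsilyloxy)-2-methylbut-1-enyl]dimethylalanate | [Li+].CCCC[Al-](C)(C)/C=C(\C)CCO[Si](C)(C)C(C)(C)C | intermediate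
20 | (E)-6-(tert-butyldimethylsilyloxy)-4-methylhex-3-en-1-ol | OCC/C=C(\C)CCO[Si](C)(C)C(C)(C)C | intermediate
21 | (E)-6-(tert-butyldimethylsilyloxy)-4-methylhex-3-enal | O=CC/C=C(\C)CCO[Si](C)(C)C(C)(C)C | intermediate
22 | alkenylchromium(III) species from 16 (Cr on C13; ligand and solvent on Cr omitted) | C=C([Cr](Cl)Cl)CC[C@@H]1[C@@]2(C)CCC[C@@](C)(C(=O)OC)[C@@H]2[C@@H](O[Si](CC)(CC)CC)C[C@@]1(C)O[Si](CC)(CC)CC | intermediate
23 | (1′S,3′E)-allylic alcohol (C13 exo-methylene; 1′-OH; 3′,4′-alkene; 6′-OTBS) | C=C(CC[C@@H]1[C@@]2(C)CCC[C@@](C)(C(=O)OC)[C@@H]2[C@@H](O[Si](CC)(CC)CC)C[C@@]1(C)O[Si](CC)(CC)CC)[C@@H](O)C/C=C(\C)CCO[Si](C)(C)C(C)(C)C | intermediate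
24 | (1′S,3′S,4′S)-3′,4′-epoxy alcohol | C=C(CC[C@@H]1[C@@]2(C)CCC[C@@](C)(C(=O)OC)[C@@H]2[C@@H](O[Si](CC)(CC)CC)C[C@@]1(C)O[Si](CC)(CC)CC)[C@@H](O)C[C@@H]1O[C@@]1(C)CCO[Si](C)(C)C(C)(C)C | intermediate
25 | (1′S,3′S,4′S)-epoxy 1′-mesylate | C=C(CC[C@@H]1[C@@]2(C)CCC[C@@](C)(C(=O)OC)[C@@H]2[C@@H](O[Si](CC)(CC)CC)C[C@@]1(C)O[Si](CC)(CC)CC)[C@@H](OS(C)(=O)=O)C[C@@H]1O[C@@]1(C)CCO[Si](C)(C)C(C)(C)C | intermediate
26 | (1′S,3′S,4′R)-4′-hydroperoxy-3′-hydroxy 1′-mesylate | C=C(CC[C@@H]1[C@@]2(C)CCC[C@@](C)(C(=O)OC)[C@@H]2[C@@H](O[Si](CC)(CC)CC)C[C@@]1(C)O[Si](CC)(CC)CC)[C@@H](OS(C)(=O)=O)C[C@H](O)[C@@](C)(CCO[Si](C)(C)C(C)(C)C)OO | intermediate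
27 | (1′R,3′S,4′R)-1,2-dioxane (O–O joins C1′ and C4′; 3′-OH; 4′-CH3 and 4′-CH2CH2OTBS) | C=C(CC[C@@H]1[C@@]2(C)CCC[C@@](C)(C(=O)OC)[C@@H]2[C@@H](O[Si](CC)(CC)CC)C[C@@]1(C)O[Si](CC)(CC)CC)[C@H]1C[C@H](O)[C@@](C)(CCO[Si](C)(C)C(C)(C)C)OO1 | intermediate
28 | tetraol (desilylated 27) | C=C(CC[C@@H]1[C@@]2(C)CCC[C@@](C)(C(=O)OC)[C@@H]2[C@@H](O)C[C@@]1(C)O)[C@H]1C[C@H](O)[C@@](C)(CCO)OO1 | intermediate
29 | 6′-aldehyde of 28 | C=C(CC[C@@H]1[C@@]2(C)CCC[C@@](C)(C(=O)OC)[C@@H]2[C@@H](O)C[C@@]1(C)O)[C@H]1C[C@H](O)[C@@](C)(CC=O)OO1 | intermediate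
30 | lactol (6′-hemiacetal with 3′-O) | C=C(CC[C@@H]1[C@@]2(C)CCC[C@@](C)(C(=O)OC)[C@@H]2[C@@H](O)C[C@@]1(C)O)[C@H]1C[C@@H]2OC(O)C[C@@]2(C)OO1 | intermediate
31 | CNP0162504.1 (1′R,3′S,4′R; trans-fused peroxy-γ-lactone; 4α-CO2Me; 6α-OH; 8α-OH) | C=C(CC[C@@H]1[C@@]2(C)CCC[C@@](C)(C(=O)OC)[C@@H]2[C@@H](O)C[C@@]1(C)O)[C@H]1C[C@@H]2OC(=O)C[C@@]2(C)OO1 | target

**Totals:** 17 steps; longest linear sequence 15 steps (steps 1–9 and 12–17, from 1).

**Three steps most likely to fail, with fallbacks**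

Step 5 (remote C–H etherification; risks are β‑scission of the 6α‑alkoxyl radical and iodination side reactions). The fallback sets out from 6 and comes back at 11. It replaces the hypoiodite/RuO4 pair by a Barton nitrite photolysis. Compound 6 is treated with NOCl in pyridine at −20 °C to give the 6α‑nitrite ester F1. Irradiation (Hg lamp, Pyrex, benzene) gives, after the same 1,5‑shift and NO recombination, the 4α‑carbaldehyde oxime F2 with the 6α‑OH free. NaNO2 in aqueous AcOH removes the oxime and the hydroxy aldehyde closes to lactol 10, which TEMPO/PhI(OAc)2 oxidises to lactone 11.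

Step 12 (ligand control at C1′ with a sensitive β,γ‑unsaturated aldehyde). The fallback sets out from 16 and 21 and comes back at 23. The coupling is run without ligand (CrCl2, cat. NiCl2, DMF) to give the C1′‑epimeric alcohols F3. These are oxidised with Dess–Martin periodinane to the α‑methylene ketone F4. Reduction with (R)-Me-CBS/catecholborane at −78 °C (alkenyl group as the large substituent) then gives 23, so the stereocentre is set by reagent‑controlled ketone reduction instead of in the C–C bond formation.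

Step 15 (new perhydrolytic annulation; risks are ionisation or SN2′ scrambling of the allylic mesylate during the acidic stage). The fallback uses known chemistry, sets out from 25 and comes back at 27. It reverses the order of the two C–O bond formations. Mesylate 25 alkylates 2‑methoxyprop‑2‑yl hydroperoxide (CsOH·H2O, DMF, 0 °C; SN2 with inversion at C1′) to give the (1′R) peroxyketal F5. AcOH/THF/H2O releases the (1′R) allylic hydroperoxide F6. Catalytic camphorsulfonic acid in CH2Cl2 then brings about 6‑endo (Markovnikov) opening of the epoxide at the tertiary C4′ with inversion to give 27.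

**Further compounds**

F1 | step 5 | 6α-nitrite ester of 6 | CC(=O)CC[C@@H]1[C@@]2(C)CCCC(C)(C)[C@@H]2[C@@H](ON=O)C[C@@]1(C)O[Si](CC)(CC)CC
F2 | step 5 | 4α-carbaldehyde (E)-oxime, 6α-hydroxy-8α-(triethylsilyloxy)-14,15-dinorlabdan-13-one series | CC(=O)CC[C@@H]1[C@@]2(C)CCC[C@@](C)(/C=N/O)[C@@H]2[C@@H](O)C[C@@]1(C)O[Si](CC)(CC)CC
F3 | step 12 | C1′-epimeric mixture of allylic alcohol 23 | C=C(CC[C@@H]1[C@@]2(C)CCC[C@@](C)(C(=O)OC)[C@@H]2[C@@H](O[Si](CC)(CC)CC)C[C@@]1(C)O[Si](CC)(CC)CC)C(O)C/C=C(\C)CCO[Si](C)(C)C(C)(C)C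
F4 | step 12 | 1′-ketone (α-methylene ketone) of 23 | C=C(CC[C@@H]1[C@@]2(C)CCC[C@@](C)(C(=O)OC)[C@@H]2[C@@H](O[Si](CC)(CC)CC)C[C@@]1(C)O[Si](CC)(CC)CC)C(=O)C/C=C(\C)CCO[Si](C)(C)C(C)(C)C
F5 | step 15 | (1′R,3′S,4′S)-epoxy 1′-(2-methoxyprop-2-yl) peroxide | C=C(CC[C@@H]1[C@@]2(C)CCC[C@@](C)(C(=O)OC)[C@@H]2[C@@H](O[Si](CC)(CC)CC)C[C@@]1(C)O[Si](CC)(CC)CC)[C@H](OOC(C)(C)OC)C[C@@H]1O[C@@]1(C)CCO[Si](C)(C)C(C)(C)C
F6 | step 15 | (1′R,3′S,4′S)-epoxy 1′-hydroperoxide | C=C(CC[C@@H]1[C@@]2(C)CCC[C@@](C)(C(=O)OC)[C@@H]2[C@@H](O[Si](CC)(CC)CC)C[C@@]1(C)O[Si](CC)(CC)CC)[C@H](OO)C[C@@H]1O[C@@]1(C)CCO[Si](C)(C)C(C)(C)C
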